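Litres per mole is the unit of the one number I carry through these flasks.

| flask | starting material | partner | remark | time |
|---|---|---|---|---|
| Saturday's | 0.0019 M (in portions, 3) | 2.5 equiv | run made earlier; portions every 25 min |  |
| Sunday's | 0.0079 M (in portions, 3) | 2.5 equiv | run made earlier; portions every 25 min |  |
| Wednesday's | 0.013 M (in portions, 3) | 2.7 equiv | run made earlier; portions every 25 min |  |
| amber | 0.0030 M | 3.80 equiv | everything together at the start | 15 h |
| grey | 0.013 M (in portions, 3) | 2.50 equiv | the portions of starting material follow each other after 25 min, the first at the start | 15 h |

| run | time / h | target / % |
|---|---|---|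
| Saturday's | 1.33 | 6.5 |
| Saturday's | 4.00 | 7.2 |
| Saturday's | 6.00 | 7.7 |
| Saturday's | 10.0 | 7.4 |
| Sunday's | 2.50 | 23.9 |
| Sunday's | 5.00 | 24.9 |
| Sunday's | 8.00 | 24.0 |
| Sunday's | 10.0 | 24.3 |
| Wednesday's | 0.833 | 23.3 |
| Wednesday's | 2.00 | 35.8 |
| Wednesday's | 5.00 | 36.4 |
| Wednesday's | 10.0 | 36.2 |

(scatter of a reading: 0.3 percentage points)

- the analysis behind the earlier runs scatters by 0.3 percentage points, standard deviation
- where the amount of starting material changes, what is given in equivalents or mol% on it follows

The readings flatten soon after the last portion: Wednesday's run reads 35.8% at 2.00 h and 36.2% at 10.0 h, so I take each plateau as a share won in a competition. But the plateau rises with the charge, from 7.4% in Saturday's run to 24.3% in Sunday's, so I suppose that the path to target is first order in [partner] while the starting material also goes by a path that needs no partner. Dividing one rate by the other drops time: target over non-target equals a constant times the mean [partner]. With that mean taken as the charge less half of what the target consumed, Wednesday's last reading gives 17.3 M⁻¹, and this quotient, a selectivity factor per unit of [partner], is my competition ratio. Saturday's and Sunday's last readings give 17.1 M⁻¹ and 17.1 M⁻¹, so the reading comes out alike in these runs from 0.0019 M to 0.013 M. But each of those runs went in by portions, so grey repeats their way and amber does not.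

- which of the two ends with the higher amount of target, in percent of the starting material charged ("neither" if they lie within 2 percentage points) (amber / grey / neither)
- target at the end, in percent of the starting material charged, amber
- target at the end, in percent of the starting material charged, grey

With that ratio, and [partner] lowered the same way, I reckon 16.2% for amber and 34.3% for grey, so grey stands 18 percentage points higher, against a margin of 2 points. The forecast has 16.1% and 34.2%, each just under mine, names grey, and says of amber: “Adding everything at once shouldn't matter for first-order loss, but this is untested, so the range is wider.”

    starting material + partner → target (k = 0.0140 M⁻¹ s⁻¹)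
    starting material → side product (k = 4.90 × 10⁻⁴ s⁻¹)
    partner → decomposed reagent (k = 1.70 × 10⁻⁴ s⁻¹)

The flask gives 19.7% for amber and 34.5% for grey, so grey ends higher. With grey's charges and amber's way of adding the starting material, the target comes to 40.8%. Read the same way, amber's result gives a ratio of 22.1 M⁻¹, higher than the 17.3 M⁻¹ read from Wednesday's run. Carried to amber's neighbour with 0.0051 M of starting material, at the same equivalents, that ratio reckons 29.1%, and that flask gives 29.6%.

The data are simulated on assumed constants; the scatter is artificial.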